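**Retrosynthetic overview**
- Target ⇐ 10-membered lactone with C14 as CH2OH and C15-O-silyl, by allylic oxidation and desilylation.
- Key disconnection, C5–C6 together with O6–C12: intramolecular Ni/Cr alkenylation of a C6 aldehyde by a C5 alkenyl iodide; the C6 chromium alkoxide closes the γ-lactone on the C12 methyl ester in the same pot.
- Seco chain ⇐ C7–C8 by indium Barbier allylation of a lactol (masked C8 aldehyde) with a (Z)-2-(bromomethyl)enoate, setting C7 and C8 from C9.
- Lactol ⇐ C1=C10 by cross-metathesis of an iodo-diene (from carbocupration of a propargyl silyl ether) with an enantioenriched Morita–Baylis–Hillman (MBH) acrylate that sets C9.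
- Ring order: no ring before the key step; carbocycle and lactone then form together.

Assumption: labels C1–C15 follow germacrane numbering of the target (C6 lactone carbinol, C8 ester carbinol, C9 methoxy carbinol, C14 aldehyde, C15 hydroxymethyl), and anhydrous 4 is obtained from the commercial aqueous solution.

**Step 1**
Reactants: 1 tert-butyl(diphenyl)(prop-2-yn-1-yloxy)silane; 2 but-3-en-1-ylmagnesium bromide
Product: 3 tert-butyl{[(2E)-2-(iodomethylidene)hex-5-en-1-yl]oxy}diphenylsilane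
Conditions: 2, CuBr·SMe2 (1.2 equiv), THF, −40 °C; 1, −40 → −15 °C; I2, −40 → 0 °C
Reagents that add atoms: iodine, II
Why: Normant syn-carbocupration of the terminal alkyne (alkyl to the internal carbon, Cu to the terminal carbon; THF and the bulky silyl ether disfavour O-directed linear addition) followed by iodinolysis with retention puts iodine cis to the butenyl chain, which is the geometry of the later C4=C5 bond.

**Step 2**
Reactants: 4 2,2-dimethoxyacetaldehyde; 5 1,1,1,3,3,3-hexafluoropropan-2-yl prop-2-enoate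
Product: 6 1,1,1,3,3,3-hexafluoropropan-2-yl (3S)-3-hydroxy-4,4-dimethoxy-2-methylidenebutanoate
Conditions: β-isocupreidine (10 mol %), DMF, −55 °C
Reagents that add atoms: none
Why: Hatakeyama-type asymmetric Morita–Baylis–Hillman reaction; the quinidine-derived catalyst with the hexafluoroisopropyl acrylate selects the aldehyde face in the aldol of the ammonium enolate and sets the future C9 as (S) (same facial sense as the (R)-adducts of simple aldehydes, the descriptor changing only through CIP priority).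

**Step 3**
Reactants: 6 (S)-MBH adduct
Product: 7 1,1,1,3,3,3-hexafluoropropan-2-yl (3S)-3,4,4-trimethoxy-2-methylidenebutanoate
Conditions: MeOTf, 2,6-di-tert-butyl-4-methylpyridine, CH2Cl2, 0 °C → rt
Reagents that add atoms: methyl trifluoromethanesulfonate, COS(=O)(=O)C(F)(F)F
Why: O-methylation with a hard alkylating agent and a non-nucleophilic base avoids retro-aldol, oxa-Michael addition and attack on the activated ester, and leaves C9 untouched.

**Step 4**
Reactants: 7 O-methyl MBH acrylate; 3 iodo-diene (2.5 equiv)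
Product: 8 1,1,1,3,3,3-hexafluoropropan-2-yl (2E,6E)-6-({[tert-butyl(diphenyl)silyl]oxy}methyl)-7-iodo-2-[(1S)-1,2,2-trimethoxyethyl]hepta-2,6-dienoate
Conditions: Hoveyda–Grubbs II (10 mol %), toluene, 80 °C, Ar sweep
Reagents that add atoms: none
Why: Olefin cross-metathesis of a terminal alkene with a 1,1-disubstituted acrylate gives the thermodynamically preferred (E)-trisubstituted enoate (carbonyl trans to the chain, as with methacrylates), which fixes the C1=C10 geometry; the trisubstituted iodoalkene does not take part.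

**Step 5**
Reactants: 8 (E)-enoate
Product: 10 lactol (3S,4Z)-4-[(4E)-4-({[tert-butyl(diphenyl)silyl]oxy}methyl)-5-iodopent-4-en-1-ylidene]-3-methoxyoxolan-2-ol (anomer mixture), via allylic alcohol acetal 9 (not isolated)
Conditions: DIBAL-H (3 equiv), CH2Cl2, −78 °C; then 1 M HCl, THF, rt
Reagents that add atoms: water, O
Why: DIBAL reduction of the activated ester gives the C14 allylic alcohol, whose hydroxyl assists hydrolysis of the otherwise sluggish α-methoxy acetal through the five-membered cyclic acetal, giving a lactol that masks the C8 aldehyde and ties up C14–OH; C9 is not touched.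

**Step 6**
Reactants: 4 2,2-dimethoxyacetaldehyde; 11 methyl prop-2-enoate
Product: 12 methyl 3-hydroxy-4,4-dimethoxy-2-methylidenebutanoate (racemic)
Conditions: DABCO (0.5 equiv), dioxane/H2O, rt
Reagents that add atoms: none
Why: Standard Morita–Baylis–Hillman reaction with a reactive α-oxygenated aldehyde; the stereocentre is destroyed in the next step, so no control is needed.

**Step 7**
Reactants: 12 racemic MBH adduct
Product: 13 methyl (2Z)-2-(bromomethyl)-4,4-dimethoxybut-2-enoate
Conditions: NBS, Me2S, CH2Cl2, 0 °C → rt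
Reagents that add atoms: N-bromosuccinimide, O=C1CCC(=O)N1Br
Why: Corey–Kim-type activation of the MBH alcohol and SN2′ bromide delivery gives the thermodynamically favoured (Z)-2-(bromomethyl)enoate (acetal carbon cis to CH2Br) under conditions that spare the acetal.

**Step 8**
Reactants: 10 lactol; 13 (Z)-allylic bromide (1.5 equiv)
Product: 14 methyl (3R,4S,5S,6Z,10E)-10-({[tert-butyl(diphenyl)silyl]oxy}methyl)-3-(dimethoxymethyl)-4-hydroxy-6-(hydroxymethyl)-11-iodo-5-methoxy-2-methylideneundeca-6,10-dienoate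
Conditions: In powder (2 equiv), THF/H2O (1:1), rt
Reagents that add atoms: none
Why: Indium-mediated Barbier allylation of the lactol's open-chain α-methoxy aldehyde: the (Z)-configured allylindium reacts at its γ-carbon through a chair Zimmerman–Traxler transition state to give the C7/C8-syn adduct, and In(III) chelation between the carbonyl and the α-OMe gives the C8/C9-syn (Cram-chelate) face, so C7 and C8 are both set from C9; the hydroxy ester is isolated without acid so that it does not lactonise.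

**Step 9**
Reactants: 14 diol
Product: 15 methyl (3R,4S,5S,6Z,10E)-10-({[tert-butyl(diphenyl)silyl]oxy}methyl)-3-(dimethoxymethyl)-4-hydroxy-11-iodo-5-methoxy-2-methylidene-6-{[(triethylsilyl)oxy]methyl}undeca-6,10-dienoate
Conditions: TESCl (1.05 equiv), imidazole, CH2Cl2, −40 °C
Reagents that add atoms: chlorotriethylsilane, CC[Si](Cl)(CC)CC
Why: Selective silylation of the primary allylic C14–OH over the hindered secondary C8–OH.

**Step 10**
Reactants: 15 C14-O-TES alcohol
Product: 16 methyl (3R,4S,5S,6Z,10E)-10-({[tert-butyl(diphenyl)silyl]oxy}methyl)-3-(dimethoxymethyl)-11-iodo-5-methoxy-2-methylidene-4-[(2-methylprop-2-enoyl)oxy]-6-{[(triethylsilyl)oxy]methyl}undeca-6,10-dienoate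
Conditions: methacrylic anhydride, DMAP, Et3N, CH2Cl2, 0 °C → rt
Reagents that add atoms: methacrylic anhydride, C=C(C)C(=O)OC(=O)C(C)=C
Why: DMAP-catalysed acylation installs the C8 methacrylate with retention and blocks O8, so that only O6 can later lactonise onto C12.

**Step 11**
Reactants: 16 methacrylate
Product: 17 methyl (3R,4S,5S,6Z,10E)-10-({[tert-butyl(diphenyl)silyl]oxy}methyl)-3-formyl-6-(hydroxymethyl)-11-iodo-5-methoxy-2-methylidene-4-[(2-methylprop-2-enoyl)oxy]undeca-6,10-dienoate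
Conditions: TFA/H2O (4:1), CH2Cl2, 0 °C; used crude at once
Reagents that add atoms: water, O
Why: Mild aqueous acid hydrolyses the unhindered dimethyl acetal to the C6 aldehyde and removes the TES ether in one operation, while the TBDPS ether, the esters and the three stereocentres survive (cold, short contact to avoid enolisation of the α-branched aldehyde).

**Step 12**
Reactants: 17 iodo-aldehyde
Product: 19 (1(10)Z,4E,6R,7S,8S,9S)-15-{[tert-butyl(diphenyl)silyl]oxy}-14-hydroxy-9-methoxygermacra-1(10),4,11(13)-trien-12,6-olid-8-yl 2-methylprop-2-enoate, via chromium(III) alkoxide seco-ester 18 (not isolated)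
Conditions: CrCl2 (8 equiv), NiCl2 (5 mol %), degassed DMSO/THF (3:1), 2 mM (syringe pump), rt; aq. NH4Cl work-up
Reagents that add atoms: none
Why: Proposed new method: intramolecular Nozaki–Hiyama–Kishi alkenylation (Ni inserts into the C5–I bond with retention of alkene geometry, transmetallation to Cr(III), addition to the C6 aldehyde) closes the cis,cis-cyclodecadiene, and the resulting C6 chromium alkoxide, γ to the activated C12 ester, lactonises in the pot as in Cr-mediated 2-(bromomethyl)acrylate additions, so both rings form in one operation; C6 is expected (R) (H6/H7 trans) from a macrocyclic transition state with the C5 and C8 ring bonds pseudo-equatorial about the forming stereocentre; the closest known reactions are NHK macrocyclisations to medium rings and Cr(II) alkoxide-to-lactone closures.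

**Step 13**
Reactants: 19 macrolactone allylic alcohol
Product: 20 (1(10)E,4E,6R,7S,8S,9S)-15-{[tert-butyl(diphenyl)silyl]oxy}-9-methoxy-14-oxogermacra-1(10),4,11(13)-trien-12,6-olid-8-yl 2-methylprop-2-enoate
Conditions: MnO2 (20 equiv), CH2Cl2, rt
Reagents that add atoms: none
Why: Chemoselective MnO2 oxidation of the only free (primary allylic) alcohol gives the conjugated enal in its stable geometry (CHO trans to C2) without touching the Michael acceptors.

**Step 14**
Reactants: 20 silyl ether enal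
Product: 21 target, (1(10)E,4E,6R,7S,8S,9S)-15-hydroxy-9-methoxy-14-oxogermacra-1(10),4,11(13)-trien-12,6-olid-8-yl 2-methylprop-2-enoate
Conditions: HF·pyridine, pyridine, THF, 0 °C → rt
Reagents that add atoms: none
Why: Buffered HF·pyridine desilylation removes the primary TBDPS ether without base-induced conjugate addition, acyl migration or translactonisation.

**Compound list**
1 | tert-butyl(diphenyl)(prop-2-yn-1-yloxy)silane | C#CCO[Si](c1ccccc1)(c1ccccc1)C(C)(C)C | starting material
2 | but-3-en-1-ylmagnesium bromide | C=CCC[Mg]Br | starting material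
3 | tert-butyl{[(2E)-2-(iodomethylidene)hex-5-en-1-yl]oxy}diphenylsilane | I/C=C(/CO[Si](c1ccccc1)(c1ccccc1)C(C)(C)C)CCC=C | intermediate
4 | 2,2-dimethoxyacetaldehyde | COC(OC)C=O | starting material
5 | 1,1,1,3,3,3-hexafluoropropan-2-yl prop-2-enoate | C=CC(=O)OC(C(F)(F)F)C(F)(F)F | starting material
6 | 1,1,1,3,3,3-hexafluoropropan-2-yl (3S)-3-hydroxy-4,4-dimethoxy-2-methylidenebutanoate | FC(F)(F)C(OC(=O)C(=C)[C@H](O)C(OC)OC)C(F)(F)F | intermediate
7 | 1,1,1,3,3,3-hexafluoropropan-2-yl (3S)-3,4,4-trimethoxy-2-methylidenebutanoate | FC(F)(F)C(OC(=O)C(=C)[C@H](OC)C(OC)OC)C(F)(F)F | intermediate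
8 | 1,1,1,3,3,3-hexafluoropropan-2-yl (2E,6E)-6-({[tert-butyl(diphenyl)silyl]oxy}methyl)-7-iodo-2-[(1S)-1,2,2-trimethoxyethyl]hepta-2,6-dienoate | FC(F)(F)C(OC(=O)/C(=C/CC/C(CO[Si](c1ccccc1)(c1ccccc1)C(C)(C)C)=C\I)[C@H](OC)C(OC)OC)C(F)(F)F | intermediate
9 | (2Z,6E)-6-({[tert-butyl(diphenyl)silyl]oxy}methyl)-7-iodo-2-[(1S)-1,2,2-trimethoxyethyl]hepta-2,6-dien-1-ol | OC/C(=C/CC/C(CO[Si](c1ccccc1)(c1ccccc1)C(C)(C)C)=C\I)[C@H](OC)C(OC)OC | intermediate
10 | (3S,4Z)-4-[(4E)-4-({[tert-butyl(diphenyl)silyl]oxy}methyl)-5-iodopent-4-en-1-ylidene]-3-methoxyoxolan-2-ol (anomer mixture) | OC1OC/C(=C/CC/C(CO[Si](c2ccccc2)(c2ccccc2)C(C)(C)C)=C\I)[C@@H]1OC | intermediate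
11 | methyl prop-2-enoate | C=CC(=O)OC | starting material
12 | methyl 3-hydroxy-4,4-dimethoxy-2-methylidenebutanoate (racemic) | COC(=O)C(=C)C(O)C(OC)OC | intermediate
13 | methyl (2Z)-2-(bromomethyl)-4,4-dimethoxybut-2-enoate | COC(=O)/C(CBr)=C/C(OC)OC | intermediate
14 | methyl (3R,4S,5S,6Z,10E)-10-({[tert-butyl(diphenyl)silyl]oxy}methyl)-3-(dimethoxymethyl)-4-hydroxy-6-(hydroxymethyl)-11-iodo-5-methoxy-2-methylideneundeca-6,10-dienoate | O[C@H]([C@@H](OC)\C(CO)=C/CC/C(CO[Si](c1ccccc1)(c1ccccc1)C(C)(C)C)=C\I)[C@H](C(OC)OC)C(=C)C(=O)OC | intermediate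
15 | C14-O-triethylsilyl ether of 14 (3R,4S,5S,6Z,10E) | O[C@H]([C@@H](OC)\C(CO[Si](CC)(CC)CC)=C/CC/C(CO[Si](c1ccccc1)(c1ccccc1)C(C)(C)C)=C\I)[C@H](C(OC)OC)C(=C)C(=O)OC | intermediate
16 | C8-O-methacrylate of 15 (3R,4S,5S,6Z,10E) | C=C(C)C(=O)O[C@H]([C@@H](OC)\C(CO[Si](CC)(CC)CC)=C/CC/C(CO[Si](c1ccccc1)(c1ccccc1)C(C)(C)C)=C\I)[C@H](C(OC)OC)C(=C)C(=O)OC | intermediate
17 | methyl (3R,4S,5S,6Z,10E)-10-({[tert-butyl(diphenyl)silyl]oxy}methyl)-3-formyl-6-(hydroxymethyl)-11-iodo-5-methoxy-2-methylidene-4-[(2-methylprop-2-enoyl)oxy]undeca-6,10-dienoate | C=C(C)C(=O)O[C@H]([C@@H](OC)\C(CO)=C/CC/C(CO[Si](c1ccccc1)(c1ccccc1)C(C)(C)C)=C\I)[C@H](C=O)C(=C)C(=O)OC | intermediate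
18 | dichlorochromium(III) C6-alkoxide of the ring-closed methyl 12-ester (10-membered carbocycle, lactone still open; C7–C9 as in 17, C6 as in 19) | C=C(C)C(=O)O[C@H]1[C@@H](C(=C)C(=O)OC)[C@H](O[Cr](Cl)Cl)/C=C(/CO[Si](c2ccccc2)(c2ccccc2)C(C)(C)C)CC/C=C(/CO)[C@@H]1OC | intermediate
19 | (1(10)Z,4E,6R,7S,8S,9S)-15-{[tert-butyl(diphenyl)silyl]oxy}-14-hydroxy-9-methoxygermacra-1(10),4,11(13)-trien-12,6-olid-8-yl 2-methylprop-2-enoate | C=C(C)C(=O)O[C@H]1[C@H]2C(=C)C(=O)O[C@@H]2/C=C(/CO[Si](c3ccccc3)(c3ccccc3)C(C)(C)C)CC/C=C(/CO)[C@@H]1OC | intermediate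
20 | (1(10)E,4E,6R,7S,8S,9S)-15-{[tert-butyl(diphenyl)silyl]oxy}-9-methoxy-14-oxogermacra-1(10),4,11(13)-trien-12,6-olid-8-yl 2-methylprop-2-enoate | C=C(C)C(=O)O[C@H]1[C@H]2C(=C)C(=O)O[C@@H]2/C=C(/CO[Si](c3ccccc3)(c3ccccc3)C(C)(C)C)CC/C=C(/C=O)[C@@H]1OC | intermediate
21 | (1(10)E,4E,6R,7S,8S,9S)-15-hydroxy-9-methoxy-14-oxogermacra-1(10),4,11(13)-trien-12,6-olid-8-yl 2-methylprop-2-enoate | C=C(C)C(=O)O[C@H]1[C@H]2C(=C)C(=O)O[C@@H]2/C=C(/CO)CC/C=C(/C=O)[C@@H]1OC | target

**Step count**
Total steps: 14. Longest linear sequence: 11 steps (steps 2, 3, 4, 5, 8, 9, 10, 11, 12, 13, 14, starting from 4 and 5).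

**Steps most likely to fail**

Step 12 (Ni/Cr ring closure with lactonisation). The β-acyloxy, α-branched aldehyde 17 may eliminate or isomerise, and the Cr alkoxide may scramble the methacrylate. The fallback sets out from 15 and comes back at 20; it closes the ring on a silyl ether and acylates afterwards. 15 is silylated (TBSOTf, 2,6-lutidine) to the C8-O-tert-butyldimethylsilyl ether of 15 F7. Aqueous TFA then gives the C8-O-TBS hydroxy aldehyde F8. The same Ni/Cr closure gives the C8-O-TBS macrolactone F9, and MnO2 gives the C8-O-TBS enal F10. HF·pyridine at 0 °C removes the secondary TBS ether but not the primary TBDPS ether, giving the C8 alcohol enal F11, which is esterified with methacrylic anhydride and DMAP to give 20.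

Step 8 (indium Barbier, three stereochemical elements). Chelation by an α-OMe group in water may be weak, so the C8 face could be mixed. The fallback sets out from 13 (with 10) and comes back at 14; it replaces the chelation-dependent Barbier by a catalyst-controlled allylboration. Pd-catalysed borylation of 13 (B2pin2, Pd2(dba)3) gives methyl (2E)-4,4-dimethoxy-2-[(4,4,5,5-tetramethyl-1,3,2-dioxaborolan-2-yl)methyl]but-2-enoate F6. Chiral phosphoric acid (TRIP)-catalysed allylboration of 10 with F6 (toluene, rt) passes through a closed chair, so the boronate geometry enforces the C7/C8-syn relation and the catalyst, not the metal chelate, selects the aldehyde face; neutral work-up gives 14.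

Step 4 (cross-metathesis to a hindered trisubstituted enoate). The α-branched acrylate 7 may be too hindered. The fallback sets out from 3 and comes back at 10 (through 9); it builds C1=C10 by aldol condensation instead of metathesis.
- Lemieux–Johnson cleavage of the terminal alkene of 3 (OsO4 cat., NaIO4, 2,6-lutidine) gives (4E)-4-({[tert-butyl(diphenyl)silyl]oxy}methyl)-5-iodopent-4-enal F1.
- Noyori hydrogenation of commercial methyl 4,4-dimethoxy-3-oxobutanoate (Ru–(R)-BINAP, H2) gives methyl (3S)-3-hydroxy-4,4-dimethoxybutanoate F2, which is methylated (MeOTf, hindered pyridine) to methyl (3S)-3,4,4-trimethoxybutanoate F3.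
- The enolate of F3 is trapped in situ as its silyl ketene acetal (LDA, TMSCl, −78 °C, to prevent β-elimination of methoxide) and added to F1 (BF3·OEt2, Mukaiyama aldol) to give the β-hydroxy ester aldol adduct F4.
- MsCl/Et3N then DBU gives the (E)-enoate methyl (2E,6E)-6-({[tert-butyl(diphenyl)silyl]oxy}methyl)-7-iodo-2-[(1S)-1,2,2-trimethoxyethyl]hepta-2,6-dienoate F5, which enters step 5 unchanged (DIBAL-H; then aqueous HCl) to give 10.

**Further compounds**
F1 | step 4 | (4E)-4-({[tert-butyl(diphenyl)silyl]oxy}methyl)-5-iodopent-4-enal | O=CCC/C(CO[Si](c1ccccc1)(c1ccccc1)C(C)(C)C)=C\I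
F2 | step 4 | methyl (3S)-3-hydroxy-4,4-dimethoxybutanoate | COC(=O)C[C@H](O)C(OC)OC
F3 | step 4 | methyl (3S)-3,4,4-trimethoxybutanoate | COC(=O)C[C@H](OC)C(OC)OC
F4 | step 4 | methyl 6-({[tert-butyl(diphenyl)silyl]oxy}methyl)-3-hydroxy-7-iodo-2-[(1S)-1,2,2-trimethoxyethyl]hept-6-enoate (6E, diastereomer mixture at C2 and C3) | COC(=O)C(C(O)CC/C(CO[Si](c1ccccc1)(c1ccccc1)C(C)(C)C)=C\I)[C@H](OC)C(OC)OC
F5 | step 4 | methyl (2E,6E)-6-({[tert-butyl(diphenyl)silyl]oxy}methyl)-7-iodo-2-[(1S)-1,2,2-trimethoxyethyl]hepta-2,6-dienoate | COC(=O)/C(=C/CC/C(CO[Si](c1ccccc1)(c1ccccc1)C(C)(C)C)=C\I)[C@H](OC)C(OC)OC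
F6 | step 8 | methyl (2E)-4,4-dimethoxy-2-[(4,4,5,5-tetramethyl-1,3,2-dioxaborolan-2-yl)methyl]but-2-enoate | COC(=O)/C(CB1OC(C)(C)C(C)(C)O1)=C/C(OC)OC
F7 | step 12 | C8-O-tert-butyldimethylsilyl ether of 15 | CC(C)(C)[Si](C)(C)O[C@H]([C@@H](OC)\C(CO[Si](CC)(CC)CC)=C/CC/C(CO[Si](c1ccccc1)(c1ccccc1)C(C)(C)C)=C\I)[C@H](C(OC)OC)C(=C)C(=O)OC
F8 | step 12 | C8-O-TBS analogue of 17 (C6 aldehyde, C14 alcohol) | CC(C)(C)[Si](C)(C)O[C@H]([C@@H](OC)\C(CO)=C/CC/C(CO[Si](c1ccccc1)(c1ccccc1)C(C)(C)C)=C\I)[C@H](C=O)C(=C)C(=O)OC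
F9 | step 12 | C8-O-TBS analogue of 19 (macrolactone, C14 alcohol) | CC(C)(C)[Si](C)(C)O[C@H]1[C@H]2C(=C)C(=O)O[C@@H]2/C=C(/CO[Si](c3ccccc3)(c3ccccc3)C(C)(C)C)CC/C=C(/CO)[C@@H]1OC
F10 | step 12 | C8-O-TBS analogue of 20 (macrolactone, C14 aldehyde) | CC(C)(C)[Si](C)(C)O[C@H]1[C@H]2C(=C)C(=O)O[C@@H]2/C=C(/CO[Si](c3ccccc3)(c3ccccc3)C(C)(C)C)CC/C=C(/C=O)[C@@H]1OC
F11 | step 12 | C8 alcohol corresponding to 20 (macrolactone, C14 aldehyde, C15-O-TBDPS) | O[C@H]1[C@H]2C(=C)C(=O)O[C@@H]2/C=C(/CO[Si](c3ccccc3)(c3ccccc3)C(C)(C)C)CC/C=C(/C=O)[C@@H]1OC
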